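**Early loss.** Start at early times: the first reading of each earlier run shows how fast the starting complex goes.

| flask | starting complex | incoming ligand | protic impurity | remark | time |
|---|---|---|---|---|---|
| amber | 0.80 M | 2 equiv | 0.54 M | run made earlier |  |
| red | 0.80 M | 2 equiv | 1.2 M | run made earlier |  |
| blue | 0.40 M | 2 equiv | 0.80 M | run made earlier |  |
| flask | 0.80 M | 2.00 equiv | 0.800 M |  | 5.0 h |

| run | time / h | complex with two exchanged / % | complex with three exchanged / % | starting complex / % |
|---|---|---|---|---|
| amber | 0.250 | 3.4 | 0 | 66.1 |
| amber | 0.500 | 6.1 | 0 | 45.9 |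
| amber | 1.33 | 11.7 | 1.0 | 24.0 |
| amber | 2.50 | 7.6 | 1.7 | 14.3 |
| amber | 5.00 | 3.2 | 0 | 8.3 |
| red | 0.250 | 4.2 | 0 | 48.4 |
| red | 0.500 | 6.3 | 1.3 | 27.9 |
| red | 1.33 | 7.3 | 0.8 | 8.0 |
| red | 2.50 | 3.5 | 0 | 2.8 |
| red | 5.00 | 0 | 0.9 | 0 |
| blue | 0.250 | 0 | 0.6 | 62.3 |
| blue | 0.500 | 2.2 | 1.2 | 41.6 |
| blue | 1.33 | 6.4 | 0.6 | 12.0 |
| blue | 2.50 | 7.7 | 0 | 3.2 |
| blue | 5.00 | 2.7 | 0 | 1.0 |

(standard deviation of a reading: 1 percentage point)

- the analysis behind the earlier runs scatters by 1 percentage point, standard deviation

1. time, not beyond 5.0 h, at which the flask holds most complex with two exchanged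
2. the amount of complex with two exchanged, in percent of the starting complex charged, at that time
3. the first time at which complex with two exchanged reaches 5.2%, in the same percent

**Two rates.** At 0.250 h the amber run holds 66.1% of its starting complex and the red run 48.4%. Read as simple decay (pseudo-first-order), amber loses it at 1.66 h⁻¹ and red at 2.90 h⁻¹. Red is faster, and it differs from amber in [protic impurity].

**Your ledger.** Open the books on the starting complex, the limiting reagent. A straight line through both rates splits the loss for the flask, which shares their [starting complex] and [incoming ligand], at its 0.800 M of impurity. This is my reckoning, and it carries the scatter of the readings. The impurity entry is 1.51 h⁻¹ and the ligand entry 0.636 h⁻¹. Their ratio, the rate of loss by impurity over the rate of loss by ligand, is the quench ratio, a selectivity factor: 2.38. So at early times, by this reckoning, 29.6% of each mole lost takes the ligand route.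

**Blue check.** Scale the ligand entry to blue's 0.40 M charge and you expect 1.83 h⁻¹; blue reads 1.89 h⁻¹.

**The drift.** [Protic impurity] and [incoming ligand] both fall as they are used, so the ratio can move. It is an opening value for early times, whereas the closing books are a sum over the whole run.

**The forecast.** It gives a peak of 9.2% at 1.1 h by “Interpolating on log impurity” between amber and red, and 0.41 h for the first time from the early rises in those two runs. My ratio gives no peak, just the split.

**The result.** The flask peaks at 1.09 h with 10.5%, first reaching 5.2% at 0.373 h, so the forecast is right within the tolerance on all three. So stop it near that peak: at 2.17 h it holds 7.16%.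

    starting complex + incoming ligand ⇌ leaving ligand + complex with one exchanged (K = 0.299, k = 0.00860 L mol⁻¹ min⁻¹)
    protic impurity + starting complex → quenched substrate (k = 0.0331 L mol⁻¹ min⁻¹)
    complex with three exchanged → over-reaction product (k = 0.168 min⁻¹)
    complex with one exchanged + incoming ligand ⇌ leaving ligand + complex with two exchanged (K = 1.40, k = 0.0224 L mol⁻¹ min⁻¹)
    complex with two exchanged + incoming ligand ⇌ leaving ligand + complex with three exchanged (K = 1.00, k = 0.0153 L mol⁻¹ min⁻¹)

**Books closed.** At 5.00 h the flask has 69.0% as quenched substrate, 28.7% along the ligand route and 2.25% still as starting complex. That is a run-long ratio of 2.40, a sum over the run and so no test of my opening 2.38. Now cut the incoming ligand to 0.800 equiv. Scaling the opening ratio by the ligand charge gives 5.94 for early times. That neighbouring flask ends with 79.5% quenched and 15.1% along the ligand route, a run-long ratio of 5.26, and its complex with two exchanged peaks at 6.00%.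

All runs come from a simulation for substances that don't exist; noise was put on by code.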